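A direct plan would join two preformed flavans at the interflavan bond: 5,7,4'-tri-O-benzyl-epiafzelechin A1 would be oxidised at C4 to a 4-alkoxy derivative A2,
which a Lewis acid would ionise for Friedel–Crafts coupling with a protected epicatechin gallate A3, and hydrogenolysis would finish.
Its weakest steps would be:
(a) the supply of A1: epiafzelechin is no practical starting material, so the 2,3-cis flavan-3-ol would have to come from an asymmetric reduction of a racemic flavan-3-one, for which firm precedent is lacking;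
(b) the bimolecular coupling: the flavan-4-yl cation prefers C8, so the 4→6 isomer would need a bromine at C8 of A3 (one more step, carried to the end) and an excess of A3;
(c) the C4 oxidation of A1 with DDQ, which would be moderate and prone to over-oxidation.

The route rests on closing ring C of the upper unit last, at C4–C4a, by an intramolecular Friedel–Crafts alkylation. C4 is a diarylmethine between two phloroglucinol rings: in an open-chain C4 carbinol that already carries C6 of the lower unit, ionisation gives a cation stabilised by O5, O7 and O1 of that ring, and the tethered 3,5-bis(benzyloxy)phenyl ether, whose two ortho carbons are equivalent, closes the pyran and sets C4 trans to O3 in one operation. C2 and C3 come from an Evans glycolate aldol reaction, and the 4→6 bond is made beforehand by lithiation of C6 between two acetal ethers; no flavan-3-one reduction, C8 blocking group or C4 oxidation is needed.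

Key step: step 10

Assumption: 8, 20 and benzyl chloromethyl ether are taken as commercial; carbinol 16 is carried as both epimers at the carbinol carbon, because this center becomes planar in step 10.

Step 1
Reactants: 1 (S)-4-benzyl-2-oxazolidinone; 2 benzyloxyacetyl chloride
Product: 3 (S)-4-benzyl-3-[(benzyloxy)acetyl]oxazolidin-2-one
Conditions: n-BuLi (1.0 equiv), THF, −78 °C; 2 (1.1 equiv), −78 → 0 °C
Reagents that add atoms: none
Why: N-acylation of the lithiated Evans oxazolidinone installs the glycolate unit whose benzyl ether becomes the 3-O-benzyl group of the upper unit; no stereocenter is formed.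

Step 2
Reactants: 3 (S)-4-benzyl-3-[(benzyloxy)acetyl]oxazolidin-2-one; 4 4-(benzyloxy)benzaldehyde
Product: 6 (S)-4-benzyl-3-{(2S,3R)-2-(benzyloxy)-3-[4-(benzyloxy)phenyl]-3-hydroxypropanoyl}oxazolidin-2-one, via dibutylboron Z-enolate 5 (not isolated)
Conditions: Bu2BOTf (1.15 equiv), Et3N (1.3 equiv), CH2Cl2, −78 → 0 °C; 4 (1.2 equiv), −78 → 0 °C; pH 7 buffer, MeOH, 30 % H2O2, 0 °C
Reagents that add atoms: none
Why: Evans syn-aldol reaction: the Z boron enolate reacts through a Zimmerman–Traxler chair on the face opposite the benzyl group of the auxiliary, which should set the future C2 (3R in the chain) and C3 (2S) of the upper unit in the syn relationship that becomes 2,3-cis.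

Step 3
Reactants: 6 aldol adduct
Product: 7 (2S,3R)-2-(benzyloxy)-3-[4-(benzyloxy)phenyl]-3-hydroxy-N-methoxy-N-methylpropanamide
Conditions: MeONHMe·HCl (3 equiv), AlMe3 (3 equiv), CH2Cl2, −10 → 0 °C; cold 0.5 M HCl
Reagents that add atoms: N,O-dimethylhydroxylamine hydrochloride, CNOC.Cl
Why: aluminium amide transamidation to the Weinreb amide, assisted by the free β-hydroxyl, should remove the auxiliary without touching either stereocenter.

Step 4
Reactants: 8 3,5-bis(benzyloxy)phenylboronic acid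
Product: 9 potassium [3,5-bis(benzyloxy)phenyl]trifluoroborate
Conditions: KHF2 (3.5 equiv), MeOH/H2O, rt
Reagents that add atoms: potassium hydrogen difluoride, [K+].[F-].F
Why: conversion of a boronic acid into its trifluoroborate salt gives the aryl donor that performs best in copper-catalysed etherification of aliphatic alcohols.

Step 5
Reactants: 7 Weinreb amide; 9 potassium [3,5-bis(benzyloxy)phenyl]trifluoroborate
Product: 10 (2S,3R)-2-(benzyloxy)-3-[4-(benzyloxy)phenyl]-3-[3,5-bis(benzyloxy)phenoxy]-N-methoxy-N-methylpropanamide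
Conditions: 9 (2.0 equiv), Cu(OAc)2·H2O (0.2 equiv), DMAP (0.4 equiv), 4 Å MS, CH2Cl2, O2 (1 atm), rt
Reagents that add atoms: none
Why: Chan–Lam-type oxidative copper-catalysed O-arylation of the secondary alcohol forms the future O1–C8a ether bond under neutral conditions at room temperature, so retro-aldol cleavage and β-elimination should not intervene, and C2 keeps its configuration because its C–O bond is not broken.

Step 6
Reactants: 10 aryl ether Weinreb amide
Product: 11 (2S,3R)-2-(benzyloxy)-3-[4-(benzyloxy)phenyl]-3-[3,5-bis(benzyloxy)phenoxy]propanal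
Conditions: i-Bu2AlH (1.5 equiv), THF, −78 °C; aq. Rochelle salt; used at once
Reagents that add atoms: none
Why: Weinreb amide reduction stops at the chelated hemiaminal and should release the aldehyde (the future C4) on work-up without epimerisation of the α-alkoxy center.

Step 7
Reactants: 12 (−)-epicatechin
Product: 13 5,7,3',4'-tetrakis-O-(benzyloxymethyl)-(−)-epicatechin
Conditions: BnOCH2Cl (4.4 equiv), K2CO3 (6 equiv), DMF, 0 °C → rt, Ar
Reagents that add atoms: benzyl chloromethyl ether, ClCOCc1ccccc1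
Why: Williamson-type O-alkylation of the four phenoxides (carbonate does not deprotonate the 3-OH) installs acetal ethers that direct the lithiation of step 9 and are later cleaved by hydrogenolysis; C2 and C3 are taken from the natural product.

Step 8
Reactants: 13 tetrakis(benzyloxymethyl) ether
Product: 14 5,7,3',4'-tetrakis-O-(benzyloxymethyl)-3-O-(tert-butyldimethylsilyl)-(−)-epicatechin
Conditions: TBSCl (1.5 equiv), imidazole (3 equiv), DMF, rt
Reagents that add atoms: tert-butyldimethylsilyl chloride, CC(C)(C)[Si](C)(C)Cl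
Why: imidazole-promoted silylation masks the only acidic proton before the lithiation and keeps this oxygen distinguishable for the later galloylation.

Step 9
Reactants: 14 silyl ether of the lower unit; 11 aldehyde
Product: 16 6-{(1RS,2R,3R)-2-(benzyloxy)-3-[4-(benzyloxy)phenyl]-3-[3,5-bis(benzyloxy)phenoxy]-1-hydroxypropyl}-5,7,3',4'-tetrakis-O-(benzyloxymethyl)-3-O-(tert-butyldimethylsilyl)-(−)-epicatechin (both C1 epimers), via 6-lithio flavan 15 (not isolated)
Conditions: 14 (1.3 equiv), n-BuLi (1.25 equiv), THF, −40 → 0 °C, 1 h; −78 °C, 11 (1.0 equiv); H2O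
Reagents that add atoms: none
Why: directed ortho-metalation followed by 1,2-addition: C6–H is the only ring hydrogen flanked by two alkoxymethyl ethers whose distal oxygens both chelate lithium (C8–H has one such group and the ring oxygen), so lithiation should take place at C6 under kinetic and thermodynamic control, and the aryllithium adds to the aldehyde to form the C4–C6 interflavan bond with the regiochemistry fixed by the metal.

Step 10
Reactants: 16 carbinol (both epimers)
Product: 18 3,5,7,4'-tetra-O-benzyl-(−)-epiafzelechin-(4β→6)-[5,7,3',4'-tetrakis-O-(benzyloxymethyl)-3-O-(tert-butyldimethylsilyl)-(−)-epicatechin], via C4 benzylic cation 17 (not isolated)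
Conditions: BF3·OEt2 (0.3 equiv), 4 Å MS, CH2Cl2 (0.01 M), −78 → −30 °C; Et3N
Reagents that add atoms: none
Why: BF3 ionises the carbinol (both epimers converge) to a benzylic cation delocalised into ring A of the lower unit and stabilised by O5, O7 and O1 of that ring, far more readily than the C2 aryl ether or the acetals can ionise; the tethered 3,5-bis(benzyloxy)phenyl ether then attacks through one of its two equivalent ortho carbons, and loss of a proton restores the arene. The closest known reaction type is the acid-mediated dehydrative intramolecular Friedel–Crafts alkylation of 1-aryl-3-aryloxypropan-1-ols to 4-arylchromans, the intramolecular counterpart of the flavan-4-yl cation–phloroglucinol coupling. Ring C (O1, C2, C3, C4, C4a, C8a) is closed in a 6-exo-trig mode: C4a attacks the cationic C4, whose π bond to the lower ring lies outside the new ring. C4 is the only new stereocenter and is controlled by C2 and C3: in the chair-like transition state the 2-aryl group is equatorial, the 3-benzyloxy group therefore axial, and the lower-unit aryl takes the pseudo-axial position anti to O3, which also avoids peri strain with the 5-benzyloxy group, so the 3,4-trans (4β) product should form. The step needs facial selectivity at C4 (secured as described) and chemoselective ionisation at C4 (secured by the trioxygenated ring); no regiochemical choice arises on ring A of the upper unit because the ether is symmetric.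

Step 11
Reactants: 18 protected dimer
Product: 19 3,5,7,4'-tetra-O-benzyl-(−)-epiafzelechin-(4β→6)-[5,7,3',4'-tetrakis-O-(benzyloxymethyl)-(−)-epicatechin]
Conditions: Bu4NF (1.5 equiv), AcOH (1.5 equiv), THF, 0 °C → rt
Reagents that add atoms: none
Why: fluoride-induced cleavage of the silyl ether, buffered with acetic acid, should free only the 3-OH of the lower unit, the 3-oxygen of the upper unit staying benzylated.

Step 12
Reactants: 19 mono-alcohol; 20 3,4,5-tris(benzyloxy)benzoic acid
Product: 21 3,5,7,4'-tetra-O-benzyl-(−)-epiafzelechin-(4β→6)-[5,7,3',4'-tetrakis-O-(benzyloxymethyl)-(−)-epicatechin 3-O-(3,4,5-tri-O-benzylgallate)]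
Conditions: 20 (3 equiv), DCC (3 equiv), DMAP (0.5 equiv), CH2Cl2, rt
Reagents that add atoms: none
Why: Steglich esterification (DCC activation, DMAP acyl transfer) acylates the single free hydroxyl at oxygen, so C3 of the lower unit keeps its configuration.

Step 13
Reactants: 21 fully protected gallate
Product: 22 (−)-epiafzelechin-(4β→6)-(−)-epicatechin 3-O-gallate
Conditions: H2 (1 atm), 20 % Pd(OH)2/C, THF/MeOH (1:1), rt; filter, lyophilise
Reagents that add atoms: none
Why: catalytic hydrogenolysis cleaves the seven benzyl ethers and the four benzyloxymethyl ethers (the hemiformals left behind lose formaldehyde) under neutral conditions that should leave the gallate ester, the interflavan bond and all five stereocenters intact.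

Compound list
1 | (S)-4-benzyl-2-oxazolidinone | O=C1N[C@@H](Cc2ccccc2)CO1 | starting material
2 | benzyloxyacetyl chloride | O=C(Cl)COCc1ccccc1 | starting material
3 | (S)-4-benzyl-3-[(benzyloxy)acetyl]oxazolidin-2-one | O=C(COCc1ccccc1)N1C(=O)OC[C@@H]1Cc1ccccc1 | intermediate
4 | 4-(benzyloxy)benzaldehyde | O=Cc1ccc(OCc2ccccc2)cc1 | starting material
5 | dibutylboron (Z)-enolate of 3 | CCCCB(CCCC)O/C(=C\OCc1ccccc1)N1C(=O)OC[C@@H]1Cc1ccccc1 | intermediate (not isolated)
6 | (S)-4-benzyl-3-{(2S,3R)-2-(benzyloxy)-3-[4-(benzyloxy)phenyl]-3-hydroxypropanoyl}oxazolidin-2-one | O[C@H](c1ccc(OCc2ccccc2)cc1)[C@H](OCc1ccccc1)C(=O)N1C(=O)OC[C@@H]1Cc1ccccc1 | intermediate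
7 | (2S,3R)-2-(benzyloxy)-3-[4-(benzyloxy)phenyl]-3-hydroxy-N-methoxy-N-methylpropanamide | O[C@H](c1ccc(OCc2ccccc2)cc1)[C@H](OCc1ccccc1)C(=O)N(C)OC | intermediate
8 | 3,5-bis(benzyloxy)phenylboronic acid | OB(O)c1cc(OCc2ccccc2)cc(OCc2ccccc2)c1 | starting material
9 | potassium [3,5-bis(benzyloxy)phenyl]trifluoroborate | [K+].F[B-](F)(F)c1cc(OCc2ccccc2)cc(OCc2ccccc2)c1 | intermediate
10 | (2S,3R)-2-(benzyloxy)-3-[4-(benzyloxy)phenyl]-3-[3,5-bis(benzyloxy)phenoxy]-N-methoxy-N-methylpropanamide | c1c(OCc2ccccc2)cc(OCc2ccccc2)cc1O[C@H](c1ccc(OCc2ccccc2)cc1)[C@H](OCc1ccccc1)C(=O)N(C)OC | intermediate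
11 | (2S,3R)-2-(benzyloxy)-3-[4-(benzyloxy)phenyl]-3-[3,5-bis(benzyloxy)phenoxy]propanal | c1c(OCc2ccccc2)cc(OCc2ccccc2)cc1O[C@H](c1ccc(OCc2ccccc2)cc1)[C@H](OCc1ccccc1)C=O | intermediate
12 | (−)-epicatechin, (2R,3R) | O[C@@H]1Cc2c(O)cc(O)cc2O[C@@H]1c1ccc(O)c(O)c1 | starting material
13 | 5,7,3',4'-tetrakis-O-(benzyloxymethyl)-(−)-epicatechin | O[C@@H]1Cc2c(OCOCc3ccccc3)cc(OCOCc3ccccc3)cc2O[C@@H]1c1ccc(OCOCc2ccccc2)c(OCOCc2ccccc2)c1 | intermediate
14 | 5,7,3',4'-tetrakis-O-(benzyloxymethyl)-3-O-(tert-butyldimethylsilyl)-(−)-epicatechin | CC(C)(C)[Si](C)(C)O[C@@H]1Cc2c(OCOCc3ccccc3)cc(OCOCc3ccccc3)cc2O[C@@H]1c1ccc(OCOCc2ccccc2)c(OCOCc2ccccc2)c1 | intermediate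
15 | 6-lithio derivative of 14 | CC(C)(C)[Si](C)(C)O[C@@H]1Cc2c(OCOCc3ccccc3)c([Li])c(OCOCc3ccccc3)cc2O[C@@H]1c1ccc(OCOCc2ccccc2)c(OCOCc2ccccc2)c1 | intermediate (not isolated)
16 | 6-{(1RS,2R,3R)-2-(benzyloxy)-3-[4-(benzyloxy)phenyl]-3-[3,5-bis(benzyloxy)phenoxy]-1-hydroxypropyl}-5,7,3',4'-tetrakis-O-(benzyloxymethyl)-3-O-(tert-butyldimethylsilyl)-(−)-epicatechin (both epimers at the carbinol carbon) | CC(C)(C)[Si](C)(C)O[C@@H]1Cc2c(cc(OCOCc3ccccc3)c(C(O)[C@@H](OCc3ccccc3)[C@H](Oc3cc(OCc4ccccc4)cc(OCc4ccccc4)c3)c3ccc(OCc4ccccc4)cc3)c2OCOCc2ccccc2)O[C@@H]1c1ccc(OCOCc2ccccc2)c(OCOCc2ccccc2)c1 | intermediate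
17 | C4 benzylic cation from 16 (delocalised into ring A of the lower unit) | CC(C)(C)[Si](C)(C)O[C@@H]1Cc2c(cc(OCOCc3ccccc3)c([CH+][C@@H](OCc3ccccc3)[C@H](Oc3cc(OCc4ccccc4)cc(OCc4ccccc4)c3)c3ccc(OCc4ccccc4)cc3)c2OCOCc2ccccc2)O[C@@H]1c1ccc(OCOCc2ccccc2)c(OCOCc2ccccc2)c1 | intermediate (not isolated)
18 | 3,5,7,4'-tetra-O-benzyl-(−)-epiafzelechin-(4β→6)-[5,7,3',4'-tetrakis-O-(benzyloxymethyl)-3-O-(tert-butyldimethylsilyl)-(−)-epicatechin] | CC(C)(C)[Si](C)(C)O[C@@H]1Cc2c(cc(OCOCc3ccccc3)c([C@H]3c4c(OCc5ccccc5)cc(OCc5ccccc5)cc4O[C@H](c4ccc(OCc5ccccc5)cc4)[C@@H]3OCc3ccccc3)c2OCOCc2ccccc2)O[C@@H]1c1ccc(OCOCc2ccccc2)c(OCOCc2ccccc2)c1 | intermediate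
19 | 3,5,7,4'-tetra-O-benzyl-(−)-epiafzelechin-(4β→6)-[5,7,3',4'-tetrakis-O-(benzyloxymethyl)-(−)-epicatechin] | O[C@@H]1Cc2c(cc(OCOCc3ccccc3)c([C@H]3c4c(OCc5ccccc5)cc(OCc5ccccc5)cc4O[C@H](c4ccc(OCc5ccccc5)cc4)[C@@H]3OCc3ccccc3)c2OCOCc2ccccc2)O[C@@H]1c1ccc(OCOCc2ccccc2)c(OCOCc2ccccc2)c1 | intermediate
20 | 3,4,5-tris(benzyloxy)benzoic acid | OC(=O)c1cc(OCc2ccccc2)c(OCc2ccccc2)c(OCc2ccccc2)c1 | starting material
21 | 3,5,7,4'-tetra-O-benzyl-(−)-epiafzelechin-(4β→6)-[5,7,3',4'-tetrakis-O-(benzyloxymethyl)-(−)-epicatechin 3-O-(3,4,5-tri-O-benzylgallate)] | O=C(O[C@@H]1Cc2c(cc(OCOCc3ccccc3)c([C@H]3c4c(OCc5ccccc5)cc(OCc5ccccc5)cc4O[C@H](c4ccc(OCc5ccccc5)cc4)[C@@H]3OCc3ccccc3)c2OCOCc2ccccc2)O[C@@H]1c1ccc(OCOCc2ccccc2)c(OCOCc2ccccc2)c1)c1cc(OCc2ccccc2)c(OCc2ccccc2)c(OCc2ccccc2)c1 | intermediate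
22 | (−)-epiafzelechin-(4β→6)-(−)-epicatechin 3-O-gallate; upper unit 2R,3R,4S (2,3-cis-3,4-trans), lower unit 2R,3R | O=C(O[C@@H]1Cc2c(cc(O)c([C@H]3c4c(O)cc(O)cc4O[C@H](c4ccc(O)cc4)[C@@H]3O)c2O)O[C@@H]1c1ccc(O)c(O)c1)c1cc(O)c(O)c(O)c1 | target

Total step count: 13. Longest linear sequence: 10 steps (1, 2, 3, 5, 6, 9, 10, 11, 12, 13).

Steps most likely to fail

Step 9. Lithiation may not discriminate well enough between C6 and C8, which would end in the 4→8 isomer, and the aryllithium may deprotonate the aldehyde, with loss of the β-aryloxy group, instead of adding. Fallback (C8 closed before metalation): setting out from 14, NBS (CH2Cl2, −78 °C) would brominate C8, the position preferred in electrophilic substitution, to give 8-bromo-5,7,3',4'-tetrakis-O-(benzyloxymethyl)-3-O-(tert-butyldimethylsilyl)-(−)-epicatechin F1. C6–H is then the only hydrogen left on ring A; deprotonation with lithium 2,2,6,6-tetramethylpiperidide (THF, −78 °C), a base that does not exchange bromine, and addition to 11 would give the 8-bromo analogue of carbinol 16 F2. Bromine–lithium exchange (t-BuLi, THF, −78 °C) and protonation with MeOH would return carbinol 16.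

Step 5. The hindered secondary benzylic alcohol may bind copper slowly, so that protodeboronation and phenol formation consume the aryl donor, or the alcohol may be oxidised to the ketone. Fallback (ether by substitution with inversion instead of O-arylation with retention): setting out from aldehyde 4, Z-selective Horner–Wadsworth–Emmons olefination with ethyl (diphenoxyphosphoryl)acetate (NaH, THF, −78 °C) would give ethyl (Z)-3-[4-(benzyloxy)phenyl]prop-2-enoate F3. Jacobsen–Katsuki epoxidation ((S,S)-[N,N'-bis(3,5-di-tert-butylsalicylidene)cyclohexane-1,2-diaminato]manganese chloride, NaOCl, 4-phenylpyridine N-oxide, CH2Cl2, 0 °C) would give the cis-glycidate ethyl (2S,3S)-3-[4-(benzyloxy)phenyl]oxirane-2-carboxylate F4. Opening at the benzylic carbon by 3,5-bis(benzyloxy)phenol (Cs2CO3, DMF, 50 °C, inversion) would give ethyl (2S,3R)-3-[3,5-bis(benzyloxy)phenoxy]-3-[4-(benzyloxy)phenyl]-2-hydroxypropanoate F5, O-benzylation (BnBr, Ag2O, CH2Cl2) ethyl (2S,3R)-2-(benzyloxy)-3-[3,5-bis(benzyloxy)phenoxy]-3-[4-(benzyloxy)phenyl]propanoate F6, and i-Bu2AlH (CH2Cl2, −78 °C) aldehyde 11.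

Step 10. The Lewis acid may strip acetal or silyl groups, or the cation may lose the C3 proton to an enol ether, faster than the ring closes. Fallback (solvolytic instead of acid-promoted ionisation): setting out from 16, acetylation (Ac2O, DMAP, pyridine, 0 °C) would give the acetate of carbinol 16 F7. This ester should ionise on dissolution in (CF3)2CHOH/CH2Cl2 buffered with 2,6-di-tert-butylpyridine at 0 °C, and the same cation would close ring C to 18 without added acid.

Further compounds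
F1 | step 9 | 8-bromo-5,7,3',4'-tetrakis-O-(benzyloxymethyl)-3-O-(tert-butyldimethylsilyl)-(−)-epicatechin | CC(C)(C)[Si](C)(C)O[C@@H]1Cc2c(OCOCc3ccccc3)cc(OCOCc3ccccc3)c(Br)c2O[C@@H]1c1ccc(OCOCc2ccccc2)c(OCOCc2ccccc2)c1
F2 | step 9 | 8-bromo analogue of carbinol 16 (both epimers at the carbinol carbon) | CC(C)(C)[Si](C)(C)O[C@@H]1Cc2c(c(Br)c(OCOCc3ccccc3)c(C(O)[C@@H](OCc3ccccc3)[C@H](Oc3cc(OCc4ccccc4)cc(OCc4ccccc4)c3)c3ccc(OCc4ccccc4)cc3)c2OCOCc2ccccc2)O[C@@H]1c1ccc(OCOCc2ccccc2)c(OCOCc2ccccc2)c1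
F3 | step 5 | ethyl (Z)-3-[4-(benzyloxy)phenyl]prop-2-enoate | CCOC(=O)/C=C\c1ccc(OCc2ccccc2)cc1
F4 | step 5 | ethyl (2S,3S)-3-[4-(benzyloxy)phenyl]oxirane-2-carboxylate (cis) | O1[C@@H](c2ccc(OCc3ccccc3)cc2)[C@H]1C(=O)OCC
F5 | step 5 | ethyl (2S,3R)-3-[3,5-bis(benzyloxy)phenoxy]-3-[4-(benzyloxy)phenyl]-2-hydroxypropanoate | c1c(OCc2ccccc2)cc(OCc2ccccc2)cc1O[C@H](c1ccc(OCc2ccccc2)cc1)[C@H](O)C(=O)OCC
F6 | step 5 | ethyl (2S,3R)-2-(benzyloxy)-3-[3,5-bis(benzyloxy)phenoxy]-3-[4-(benzyloxy)phenyl]propanoate | c1c(OCc2ccccc2)cc(OCc2ccccc2)cc1O[C@H](c1ccc(OCc2ccccc2)cc1)[C@H](OCc1ccccc1)C(=O)OCC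
F7 | step 10 | acetate of carbinol 16 (both epimers at the acetoxy carbon) | CC(C)(C)[Si](C)(C)O[C@@H]1Cc2c(cc(OCOCc3ccccc3)c(C(OC(C)=O)[C@@H](OCc3ccccc3)[C@H](Oc3cc(OCc4ccccc4)cc(OCc4ccccc4)c3)c3ccc(OCc4ccccc4)cc3)c2OCOCc2ccccc2)O[C@@H]1c1ccc(OCOCc2ccccc2)c(OCOCc2ccccc2)c1
A1 | direct plan | 5,7,4'-tri-O-benzyl-(−)-epiafzelechin, (2R,3R) | O[C@@H]1Cc2c(OCc3ccccc3)cc(OCc3ccccc3)cc2O[C@@H]1c1ccc(OCc2ccccc2)cc1
A2 | direct plan | (2R,3R,4S)-5,7-bis(benzyloxy)-2-[4-(benzyloxy)phenyl]-4-(2-ethoxyethoxy)chroman-3-ol | O[C@@H]1[C@@H](OCCOCC)c2c(OCc3ccccc3)cc(OCc3ccccc3)cc2O[C@@H]1c1ccc(OCc2ccccc2)cc1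
A3 | direct plan | 8-bromo-5,7,3',4'-tetra-O-benzyl-(−)-epicatechin 3-O-(3,4,5-tri-O-benzylgallate) | O=C(O[C@@H]1Cc2c(OCc3ccccc3)cc(OCc3ccccc3)c(Br)c2O[C@@H]1c1ccc(OCc2ccccc2)c(OCc2ccccc2)c1)c1cc(OCc2ccccc2)c(OCc2ccccc2)c(OCc2ccccc2)c1
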